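The depside is disconnected at the ester between the ring A carbonyl and O3' of ring B, and ring B at both C6'–propyl and C1'–CO2H. Because C1' and C6' are adjacent and C2' carries a methoxy group, they are formed as the two termini of an aryne: the C2' oxygen polarizes the triple bond so that propylmagnesium chloride attacks C6' and magnesium ends at C1', where carbon dioxide is captured. One operation thus sets both carbon substituents. The precursor is an ortho-iodoaryl triflate (iodine at C6', triflate at C1') with O3' as methoxymethyl ether and O4' as benzyl ether, told apart earlier while O4' is para to a formyl group.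

Key step: step 9

Remark: ring B positions are written C1'–C6' throughout (C1' carries the carboxyl group of the target and the formyl carbon of the starting aldehyde, C2' the methoxy group, C3' the ester oxygen, C4' the free hydroxyl, C6' the propyl group); the target is achiral, so no step has to set configuration.

Step 1
Reactants: 1 2,3,4-trihydroxybenzaldehyde; 2 dichlorodiphenylmethane
Product: 3 4-hydroxy-2,2-diphenyl-1,3-benzodioxole-5-carbaldehyde
Conditions: 2 (1.1 equiv), Ph2O, 175 °C
Reagents that add atoms: none
Why: Catechol ketalization with a gem-dichloride, in which the 2-hydroxyl stays hydrogen-bonded to the formyl group, so the free 3,4-diol should close the five-membered diphenylmethylene ketal with loss of HCl.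

Step 2
Reactants: 3 4-hydroxy-2,2-diphenyl-1,3-benzodioxole-5-carbaldehyde
Product: 4 4-methoxy-2,2-diphenyl-1,3-benzodioxole-5-carbaldehyde
Conditions: MeI, K2CO3, DMF, 40 °C
Reagents that add atoms: iodomethane, CI
Why: Williamson ether synthesis on the only free phenol, which fixes the methyl group on O2' while the ketal and the aldehyde are inert.

Step 3
Reactants: 4 4-methoxy-2,2-diphenyl-1,3-benzodioxole-5-carbaldehyde
Product: 5 3,4-dihydroxy-2-methoxybenzaldehyde
Conditions: AcOH/H2O (4:1), reflux
Reagents that add atoms: none
Why: Acid-catalyzed ketal hydrolysis through the diphenyl-stabilized oxocarbenium ion frees the catechol, while the aryl methyl ether and the aldehyde are untouched.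

Step 4
Reactants: 5 3,4-dihydroxy-2-methoxybenzaldehyde
Product: 6 4-(benzyloxy)-3-hydroxy-2-methoxybenzaldehyde
Conditions: BnBr (1.05 equiv), NaHCO3, NaI (cat.), DMF, 40 °C
Reagents that add atoms: benzyl bromide, BrCc1ccccc1
Why: Regioselective Williamson mono-alkylation, in which the 4-hydroxyl is para to the formyl group and therefore the more acidic and also the less hindered phenol, so the weak base should ionize and benzylate it alone, as in the mono-benzylation of 3,4-dihydroxybenzaldehyde.

Step 5
Reactants: 6 4-(benzyloxy)-3-hydroxy-2-methoxybenzaldehyde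
Product: 7 4-(benzyloxy)-2-methoxy-3-(methoxymethoxy)benzaldehyde
Conditions: MOMCl, iPr2NEt, CH2Cl2, 0 °C → rt
Reagents that add atoms: chloromethyl methyl ether, COCCl
Why: Acetal protection (methoxymethylation) of the remaining phenol by SN1-type alkylation with the reactive α-chloro ether, which copes with the two flanking oxygen substituents.

Step 6
Reactants: 7 4-(benzyloxy)-2-methoxy-3-(methoxymethoxy)benzaldehyde
Product: 9 4-(benzyloxy)-2-methoxy-3-(methoxymethoxy)phenol, via aryl formate 8 (not isolated)
Conditions: mCPBA, CH2Cl2, 0 °C → rt; then K2CO3 (cat.), MeOH, rt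
Reagents that add atoms: 3-chloroperoxybenzoic acid, OOC(=O)c1cccc(Cl)c1
Why: Baeyer–Villiger oxidation of an electron-rich benzaldehyde (Dakin-type), in which the aryl group with ortho and para oxygen donors migrates in the Criegee adduct in preference to hydride and the formate is then methanolyzed by catalytic carbonate.

Step 7
Reactants: 9 4-(benzyloxy)-2-methoxy-3-(methoxymethoxy)phenol
Product: 10 4-(benzyloxy)-6-iodo-2-methoxy-3-(methoxymethoxy)phenol
Conditions: I2 (1.05 equiv), NaHCO3, THF/H2O, 0 °C → rt
Reagents that add atoms: iodine, II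
Why: Electrophilic aromatic iodination under phenol(ate) control, since of the two free ring positions only C6' is ortho to the hydroxyl (the para position is blocked) and it is also para to O3', so iodine should enter there and not at C5'.

Step 8
Reactants: 10 4-(benzyloxy)-6-iodo-2-methoxy-3-(methoxymethoxy)phenol
Product: 11 4-(benzyloxy)-6-iodo-2-methoxy-3-(methoxymethoxy)phenyl trifluoromethanesulfonate
Conditions: Tf2O, pyridine, CH2Cl2, 0 °C
Reagents that add atoms: trifluoromethanesulfonic anhydride, FC(F)(F)S(=O)(=O)OS(=O)(=O)C(F)(F)F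
Why: O-Sulfonylation of the phenol with triflic anhydride and pyridine gives the aryl triflate, the ethers and the aryl iodide being inert.

Step 9
Reactants: 11 4-(benzyloxy)-6-iodo-2-methoxy-3-(methoxymethoxy)phenyl trifluoromethanesulfonate; 12 propylmagnesium chloride; 13 carbon dioxide
Product: 17 4-(benzyloxy)-2-methoxy-3-(methoxymethoxy)-6-propylbenzoic acid, via magnesiated aryl triflate 14 (not isolated), via aryne 15 (not isolated), via arylmagnesium chloride 16 (not isolated)
Conditions: 12 (4 equiv), THF, −78 → −30 °C, 11 added slowly; then 13 (dry gas), −30 °C → rt; then 1 M HCl, 0 °C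
Reagents that add atoms: none
Why: Iodine–magnesium exchange at C6' gives 14, whose magnesium and triflate sit on neighboring carbons, so MgCl(OTf) is lost at low temperature to form aryne 15 across C1'–C6'; a second equivalent of the propyl Grignard reagent adds across the strained bond to give 16, and carbon dioxide then carboxylates the C1'–Mg bond. The closest known reaction type is aryne generation from ortho-iodoaryl sulfonates by halogen–magnesium exchange, followed by carbomagnesiation of the aryne and trapping of the new arylmagnesium with an electrophile. No ring is closed and no stereocenter is created. The step needs regioselective addition to an unsymmetrical aryne, and the C2' methoxy group secures it: its oxygen withdraws electron density through the sigma framework, so the nucleophile enters at the distal and less hindered C6' and the carbanion develops at C1', in the ring plane next to the oxygen-bearing carbon, where the methoxy oxygen can also coordinate magnesium. Exchange at iodine should outrun attack of the Grignard reagent at the sulfonyl sulfur at −78 °C, and slow addition of 11 to an excess of 12 keeps arylmagnesium species from competing with propyl for the aryne. The methoxymethyl and benzyl ethers are inert to these reagents.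

Step 10
Reactants: 17 4-(benzyloxy)-2-methoxy-3-(methoxymethoxy)-6-propylbenzoic acid
Product: 18 benzyl 4-(benzyloxy)-2-methoxy-3-(methoxymethoxy)-6-propylbenzoate
Conditions: BnBr, K2CO3, DMF, rt
Reagents that add atoms: benzyl bromide, BrCc1ccccc1
Why: Carboxylate O-alkylation (SN2 at the benzylic carbon of BnBr), the standard way to esterify a 2,6-disubstituted benzoic acid whose carbonyl carbon is shielded.

Step 11
Reactants: 18 benzyl 4-(benzyloxy)-2-methoxy-3-(methoxymethoxy)-6-propylbenzoate
Product: 19 benzyl 4-(benzyloxy)-3-hydroxy-2-methoxy-6-propylbenzoate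
Conditions: conc. HCl (cat.), MeOH/THF, 45 °C
Reagents that add atoms: none
Why: Acid-catalyzed acetal cleavage (transacetalization to methanol) removes the methoxymethyl group and frees O3' alone, while the benzyl ether and the hindered benzyl ester resist dilute acid.

Step 12
Reactants: 20 5-propylresorcinol
Product: 22 2,4-dihydroxy-6-propylbenzaldehyde, via iminium chloride 21 (not isolated)
Conditions: POCl3, DMF, 0 °C → rt; then H2O, 50 °C
Reagents that add atoms: N,N-dimethylformamide, CN(C)C=O; water, O
Why: Vilsmeier–Haack formylation, in which the chloroiminium ion attacks the resorcinol ring para to one hydroxyl and ortho to the other (C4), the position known to react in 5-alkylresorcinols, and water then hydrolyzes the iminium salt.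

Step 13
Reactants: 22 2,4-dihydroxy-6-propylbenzaldehyde
Product: 23 2,4-bis(benzyloxy)-6-propylbenzaldehyde
Conditions: BnBr (2.5 equiv), K2CO3, DMF, 60 °C
Reagents that add atoms: benzyl bromide, BrCc1ccccc1
Why: Double Williamson etherification, the excess base and warming also alkylating the hydrogen-bonded 2-hydroxyl.

Step 14
Reactants: 23 2,4-bis(benzyloxy)-6-propylbenzaldehyde
Product: 24 2,4-bis(benzyloxy)-6-propylbenzoic acid
Conditions: NaClO2, NaH2PO4, 2-methyl-2-butene, tBuOH/THF/H2O, rt
Reagents that add atoms: sodium chlorite, [Na+].[O-]Cl=O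
Why: Pinnick oxidation of the aldehyde to the acid with chlorous acid, the alkene scavenging HOCl so that the electron-rich ring is not chlorinated.

Step 15
Reactants: 24 2,4-bis(benzyloxy)-6-propylbenzoic acid; 19 benzyl 4-(benzyloxy)-3-hydroxy-2-methoxy-6-propylbenzoate
Product: 27 benzyl 4-(benzyloxy)-3-{[2,4-bis(benzyloxy)-6-propylbenzoyl]oxy}-2-methoxy-6-propylbenzoate, via acid chloride 25 (not isolated), via sodium phenoxide 26 (not isolated)
Conditions: 24, (COCl)2, DMF (cat.), CH2Cl2, 0 °C → rt, evaporation; 19, NaH, THF, 0 °C; then the acid chloride, 0 °C → rt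
Reagents that add atoms: none
Why: Acyl chloride formation with oxalyl chloride under DMF catalysis followed by O-acylation of a preformed phenoxide (Schotten–Baumann-type esterification), the strongly nucleophilic phenoxide and the small, highly electrophilic acyl chloride being chosen because both partners carry two ortho substituents.

Step 16
Reactants: 27 benzyl 4-(benzyloxy)-3-{[2,4-bis(benzyloxy)-6-propylbenzoyl]oxy}-2-methoxy-6-propylbenzoate
Product: 28 3-[(2,4-dihydroxy-6-propylbenzoyl)oxy]-4-hydroxy-2-methoxy-6-propylbenzoic acid
Conditions: H2 (1 atm), Pd/C (10%), EtOAc, rt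
Reagents that add atoms: none
Why: Catalytic hydrogenolysis of the three benzyl ethers and the benzyl ester under neutral conditions, which should leave the depside aryl ester (no benzylic C–O bond) intact and avoid acyl migration to O4'.

Compound list
1 | 2,3,4-trihydroxybenzaldehyde | O=Cc1ccc(O)c(O)c1O | starting material
2 | dichlorodiphenylmethane | ClC(Cl)(c1ccccc1)c1ccccc1 | starting material
3 | 4-hydroxy-2,2-diphenyl-1,3-benzodioxole-5-carbaldehyde | O=Cc1ccc2OC(c3ccccc3)(c3ccccc3)Oc2c1O | intermediate
4 | 4-methoxy-2,2-diphenyl-1,3-benzodioxole-5-carbaldehyde | COc1c(C=O)ccc2OC(c3ccccc3)(c3ccccc3)Oc12 | intermediate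
5 | 3,4-dihydroxy-2-methoxybenzaldehyde | COc1c(C=O)ccc(O)c1O | intermediate
6 | 4-(benzyloxy)-3-hydroxy-2-methoxybenzaldehyde | COc1c(C=O)ccc(OCc2ccccc2)c1O | intermediate
7 | 4-(benzyloxy)-2-methoxy-3-(methoxymethoxy)benzaldehyde | COCOc1c(OCc2ccccc2)ccc(C=O)c1OC | intermediate
8 | 4-(benzyloxy)-2-methoxy-3-(methoxymethoxy)phenyl formate | COCOc1c(OCc2ccccc2)ccc(OC=O)c1OC | intermediate
9 | 4-(benzyloxy)-2-methoxy-3-(methoxymethoxy)phenol | COCOc1c(OCc2ccccc2)ccc(O)c1OC | intermediate
10 | 4-(benzyloxy)-6-iodo-2-methoxy-3-(methoxymethoxy)phenol | COCOc1c(OCc2ccccc2)cc(I)c(O)c1OC | intermediate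
11 | 4-(benzyloxy)-6-iodo-2-methoxy-3-(methoxymethoxy)phenyl trifluoromethanesulfonate | COCOc1c(OCc2ccccc2)cc(I)c(OS(=O)(=O)C(F)(F)F)c1OC | intermediate
12 | propylmagnesium chloride | CCC[Mg]Cl | starting material
13 | carbon dioxide | O=C=O | starting material
14 | [5-(benzyloxy)-3-methoxy-4-(methoxymethoxy)-2-(trifluoromethanesulfonyloxy)phenyl]magnesium chloride (magnesium at C6') | COCOc1c(OCc2ccccc2)cc([Mg]Cl)c(OS(=O)(=O)C(F)(F)F)c1OC | intermediate
15 | 5-(benzyloxy)-3-methoxy-4-(methoxymethoxy)-1,2-didehydrobenzene (aryne across C1'–C6') | COCOC1=C(OC)C#CC=C1OCc1ccccc1 | intermediate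
16 | [4-(benzyloxy)-2-methoxy-3-(methoxymethoxy)-6-propylphenyl]magnesium chloride | CCCc1cc(OCc2ccccc2)c(OCOC)c(OC)c1[Mg]Cl | intermediate
17 | 4-(benzyloxy)-2-methoxy-3-(methoxymethoxy)-6-propylbenzoic acid | CCCc1cc(OCc2ccccc2)c(OCOC)c(OC)c1C(=O)O | intermediate
18 | benzyl 4-(benzyloxy)-2-methoxy-3-(methoxymethoxy)-6-propylbenzoate | CCCc1cc(OCc2ccccc2)c(OCOC)c(OC)c1C(=O)OCc1ccccc1 | intermediate
19 | benzyl 4-(benzyloxy)-3-hydroxy-2-methoxy-6-propylbenzoate | CCCc1cc(OCc2ccccc2)c(O)c(OC)c1C(=O)OCc1ccccc1 | intermediate
20 | 5-propylresorcinol | CCCc1cc(O)cc(O)c1 | starting material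
21 | [(2,4-dihydroxy-6-propylphenyl)methylidene]dimethylammonium chloride | CCCc1cc(O)cc(O)c1C=[N+](C)C.[Cl-] | intermediate
22 | 2,4-dihydroxy-6-propylbenzaldehyde | CCCc1cc(O)cc(O)c1C=O | intermediate
23 | 2,4-bis(benzyloxy)-6-propylbenzaldehyde | CCCc1cc(OCc2ccccc2)cc(OCc2ccccc2)c1C=O | intermediate
24 | 2,4-bis(benzyloxy)-6-propylbenzoic acid | CCCc1cc(OCc2ccccc2)cc(OCc2ccccc2)c1C(=O)O | intermediate
25 | 2,4-bis(benzyloxy)-6-propylbenzoyl chloride | CCCc1cc(OCc2ccccc2)cc(OCc2ccccc2)c1C(=O)Cl | intermediate
26 | sodium 6-(benzyloxy)-3-[(benzyloxy)carbonyl]-2-methoxy-4-propylphenolate (sodium salt of 19) | CCCc1cc(OCc2ccccc2)c([O-])c(OC)c1C(=O)OCc1ccccc1.[Na+] | intermediate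
27 | benzyl 4-(benzyloxy)-3-{[2,4-bis(benzyloxy)-6-propylbenzoyl]oxy}-2-methoxy-6-propylbenzoate | CCCc1cc(OCc2ccccc2)cc(OCc2ccccc2)c1C(=O)Oc1c(OCc2ccccc2)cc(CCC)c(C(=O)OCc2ccccc2)c1OC | intermediate
28 | 3-[(2,4-dihydroxy-6-propylbenzoyl)oxy]-4-hydroxy-2-methoxy-6-propylbenzoic acid (CNP0126444.0) | CCCc1cc(O)cc(O)c1C(=O)Oc1c(O)cc(CCC)c(C(=O)O)c1OC | target

Total step count: 16 (steps 1–11 for ring B, steps 12–14 for ring A, steps 15 and 16 for union and deprotection).
Longest linear sequence: 13 steps (steps 1–11, 15 and 16).

Steps most likely to fail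

Step 9. The exchange at iodine with a primary Grignard reagent may be slow enough for attack at the sulfonyl sulfur to compete, arylmagnesium intermediates may add to the aryne in place of propyl, and regiocontrol of the addition may be incomplete. The fallback gives up the aryne and sets the two carbon substituents by two palladium-catalyzed couplings. It sets out from 11: a Negishi coupling with nPrZnBr (PdCl2(dppf), THF, 50 °C), in which the C–I bond reacts well before the C–OTf bond, would give 4-(benzyloxy)-2-methoxy-3-(methoxymethoxy)-6-propylphenyl trifluoromethanesulfonate F1. Alkoxycarbonylation of this triflate (Pd(OAc)2, dppp, CO, BnOH, Et3N, DMF, 80 °C) would then give the benzyl ester directly, so the fallback comes back to the route at 18.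

Step 15. Acylation between a phenoxide flanked by two ortho substituents and an acyl chloride flanked by two ortho substituents may be slow, so that hydrolysis or decomposition of the acid chloride wins. The fallback changes the activation from a phenoxide attacking an acyl chloride to an acid-side acylium pathway. It sets out from 24 and 19, which would be stirred with trifluoroacetic anhydride in toluene at room temperature. Acid 24 would form 2,4-bis(benzyloxy)-6-propylbenzoic trifluoroacetic anhydride F2, which ionizes to an acylium ion stabilized by the ortho and para alkoxy groups and acylates the neutral phenol. It comes back to the route at 27.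

Step 7. Iodination may go in part to C5' (ortho to the benzyloxy group), or iodine may oxidize the very electron-rich phenol. The fallback places iodine by directed ortho-lithiation before the aldehyde is oxidized. It sets out from 7: LiN(Me)CH2CH2NMe2 in THF at −20 °C would add to the formyl group to give lithium α-amino alkoxide F3. n-BuLi would then remove the only hydrogen ortho to this directing group (C6'-H) to give aryllithium F4, iodine would give iodinated alkoxide F5, and aqueous work-up would release 4-(benzyloxy)-6-iodo-2-methoxy-3-(methoxymethoxy)benzaldehyde F6. Baeyer–Villiger oxidation (mCPBA, CH2Cl2; then K2CO3, MeOH) through 4-(benzyloxy)-6-iodo-2-methoxy-3-(methoxymethoxy)phenyl formate F7 would bring the fallback back to the route at 10.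

Further compounds
F1 | step 9 | 4-(benzyloxy)-2-methoxy-3-(methoxymethoxy)-6-propylphenyl trifluoromethanesulfonate | CCCc1cc(OCc2ccccc2)c(OCOC)c(OC)c1OS(=O)(=O)C(F)(F)F
F2 | step 15 | 2,4-bis(benzyloxy)-6-propylbenzoic trifluoroacetic anhydride | CCCc1cc(OCc2ccccc2)cc(OCc2ccccc2)c1C(=O)OC(=O)C(F)(F)F
F3 | step 7 | lithium [4-(benzyloxy)-2-methoxy-3-(methoxymethoxy)phenyl]{[2-(dimethylamino)ethyl](methyl)amino}methanolate | [Li+].[O-]C(N(C)CCN(C)C)c1ccc(OCc2ccccc2)c(OCOC)c1OC
F4 | step 7 | lithium [4-(benzyloxy)-6-lithio-2-methoxy-3-(methoxymethoxy)phenyl]{[2-(dimethylamino)ethyl](methyl)amino}methanolate | [Li+].[O-]C(N(C)CCN(C)C)c1c([Li])cc(OCc2ccccc2)c(OCOC)c1OC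
F5 | step 7 | lithium [4-(benzyloxy)-6-iodo-2-methoxy-3-(methoxymethoxy)phenyl]{[2-(dimethylamino)ethyl](methyl)amino}methanolate | [Li+].[O-]C(N(C)CCN(C)C)c1c(I)cc(OCc2ccccc2)c(OCOC)c1OC
F6 | step 7 | 4-(benzyloxy)-6-iodo-2-methoxy-3-(methoxymethoxy)benzaldehyde | O=Cc1c(I)cc(OCc2ccccc2)c(OCOC)c1OC
F7 | step 7 | 4-(benzyloxy)-6-iodo-2-methoxy-3-(methoxymethoxy)phenyl formate | O=COc1c(I)cc(OCc2ccccc2)c(OCOC)c1OC
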